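**Plan**

1. Retrosynthesis: the acyl C19–O bond of the lactone is cut first (back to a C19 nitrile and a C20 alcohol), then the C20–O bond (back to the C20 methyl and a 6β-hydroxyl), then the ring C substituents (O11, O14, C13 isopropyl), which leaves (+)-podocarpic acid.
2. Forward: rings A, B and C come intact from podocarpic acid; ring C is completed first (isopropyl from an acetyl group, O11 by ortho-oxidation of the 12-phenol, O14 through the para-quinone) and C19 is turned into the nitrile.
3. Ring B is then taken through the 7-ketone, the Δ6-alkene and an epoxide rearrangement to the 6-ketone and the 6β-alcohol.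
4. Enabling feature: C20 on C10 is syn-axial both to the 6β position of ring B and to C19 on C4 of ring A, so an oxygen radical on C6 reaches a C20 hydrogen and closes the five-membered ring O–C6–C5–C10–C20.
5. Once C7 is a ketone the C6–O bond is cut with SmI2; the oxygen stays on C20 and closes onto C19 to the six-membered lactone (C19, O, C20, C10, C5, C4); the 11,14-hydroquinone is released last via the quinone.
6. Stereochemistry: C4, C5 and C10 come from podocarpic acid and are never broken; the temporary C6 centre is set by hydride attack on the α face.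

Key step: step 17

Remark: abietane numbering is used (C18 = 4α-methyl, C19 = 4β-carbon, C20 = carbon on C10, β = the face of C20); every compound keeps the podocarpic acid configuration (4β-C19, 5α-H, 10β-C20), and (+)-podocarpic acid and all reagents named are taken as commercial.

**Route**

Step 1
Reactants: 1 (+)-podocarpic acid (12-hydroxypodocarpa-8,11,13-trien-19-oic acid)
Product: 2 methyl 12-methoxypodocarpa-8,11,13-trien-19-oate
Conditions: Me2SO4, K2CO3, acetone, reflux
Reagents that add atoms: dimethyl sulfate, COS(=O)(=O)OC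
Why: Williamson-type SN2 methylation of the phenoxide and the carboxylate caps both acidic groups and turns the phenol into an ortho-directing methyl ether; no stereocentre is touched.

Step 2
Reactants: 2 methyl 12-methoxypodocarpa-8,11,13-trien-19-oate; 3 acetyl chloride
Product: 4 methyl 13-acetyl-12-methoxypodocarpa-8,11,13-trien-19-oate
Conditions: AlCl3, CH2Cl2, 0 °C to rt
Reagents that add atoms: acetyl chloride (3), CC(=O)Cl
Why: Friedel–Crafts acylation goes ortho to the methoxy group at C13, because the other ortho carbon, C11, is shielded by the C1 methylene and C20 and the para carbon is the ring fusion.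

Step 3
Reactants: 4 methyl 13-acetyl-12-methoxypodocarpa-8,11,13-trien-19-oate
Product: 5 methyl 13-(2-hydroxypropan-2-yl)-12-methoxypodocarpa-8,11,13-trien-19-oate
Conditions: MeMgBr, THF, 0 °C
Reagents that add atoms: methylmagnesium bromide, C[Mg]Br
Why: Grignard addition to the aryl ketone is fast at 0 °C, whereas the axial, neopentyl-type C19 ester is too hindered to react.

Step 4
Reactants: 5 methyl 13-(2-hydroxypropan-2-yl)-12-methoxypodocarpa-8,11,13-trien-19-oate
Product: 6 methyl 12-methoxyabieta-8,11,13-trien-19-oate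
Conditions: Et3SiH, CF3CO2H, CH2Cl2, 0 °C to rt
Reagents that add atoms: none
Why: Ionic hydrogenation of the tertiary benzylic alcohol proceeds through the methoxy-stabilised cumyl cation, which takes hydride from the silane to give the isopropyl group.

Step 5
Reactants: 6 methyl 12-methoxyabieta-8,11,13-trien-19-oate
Product: 7 12-methoxyabieta-8,11,13-trien-19-oic acid
Conditions: n-PrSLi, HMPA, rt; then aq. HCl
Reagents that add atoms: none
Why: SN2 attack of the thiolate on the ester methyl (alkyl–oxygen cleavage) frees the hindered axial acid that resists saponification, and the aryl methyl ether is inert at room temperature.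

Step 6
Reactants: 7 12-methoxyabieta-8,11,13-trien-19-oic acid
Product: 9 12-methoxyabieta-8,11,13-trien-19-amide, via acid chloride 8 (not isolated)
Conditions: (COCl)2, DMF (cat.), CH2Cl2, 0 °C to rt; then NH3 (g), 0 °C
Reagents that add atoms: ammonia, N
Why: Acid chloride formation followed by ammonolysis is the standard acyl substitution for a hindered tertiary acid, with ammonia small enough to reach the axial carbonyl.

Step 7
Reactants: 9 12-methoxyabieta-8,11,13-trien-19-amide
Product: 10 12-methoxyabieta-8,11,13-triene-19-nitrile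
Conditions: (CF3CO)2O, pyridine, CH2Cl2, 0 °C
Reagents that add atoms: none
Why: Dehydration of the primary amide by O-trifluoroacetylation and elimination gives the nitrile, a C19 group that no neighbouring hydroxyl can acylate under neutral conditions.

Step 8
Reactants: 10 12-methoxyabieta-8,11,13-triene-19-nitrile
Product: 11 12-hydroxyabieta-8,11,13-triene-19-nitrile
Conditions: BBr3, CH2Cl2, −78 to 0 °C
Reagents that add atoms: none
Why: Lewis-acid cleavage of the aryl methyl ether (bromide attack on the O-methyl of the boron complex) frees the phenol needed for ortho-oxidation, and the nitrile only binds the reagent reversibly.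

Step 9
Reactants: 11 12-hydroxyabieta-8,11,13-triene-19-nitrile
Product: 13 11,12-dihydroxyabieta-8,11,13-triene-19-nitrile, via ortho-quinone 12 (not isolated)
Conditions: IBX, DMF, rt; then aq. Na2S2O4
Reagents that add atoms: 2-iodoxybenzoic acid (IBX), O=C1OI(=O)(O)c2ccccc12
Why: IBX ortho-oxygenation of a phenol delivers oxygen from the aryloxy-iodane to the only free ortho carbon, C11, and the ortho-quinone is reduced at once by Na2S2O4 so that it cannot tautomerise towards C7.

Step 10
Reactants: 13 11,12-dihydroxyabieta-8,11,13-triene-19-nitrile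
Product: 14 11-hydroxy-12-methoxyabieta-8,11,13-triene-19-nitrile
Conditions: MeI (1.0 equiv), Li2CO3, DMF, 40 °C, argon
Reagents that add atoms: iodomethane, CI
Why: Williamson mono-methylation with one equivalent of MeI and a weak base should favour O12, because O11 is shielded by the C1 methylene and by quaternary C10 with its C20 methyl.

Step 11
Reactants: 14 11-hydroxy-12-methoxyabieta-8,11,13-triene-19-nitrile
Product: 15 12-methoxy-11,14-dioxoabieta-8,12-diene-19-nitrile
Conditions: (KSO3)2NO, KH2PO4, acetone–H2O, rt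
Reagents that add atoms: potassium nitrosodisulfonate, [K+].[K+].[O]N(S(=O)(=O)[O-])S(=O)(=O)[O-]
Why: Teuber oxidation turns the 11-phenol into its phenoxyl radical, which is trapped at the free para carbon C14 and collapses to the para-quinone, so O14 is placed without any directing group.

Step 12
Reactants: 15 12-methoxy-11,14-dioxoabieta-8,12-diene-19-nitrile
Product: 17 11,12,14-trimethoxyabieta-8,11,13-triene-19-nitrile, via hydroquinone 16 (not isolated)
Conditions: Na2S2O4, aq. NaOH, Bu4NBr (cat.), Me2SO4, THF, rt, argon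
Reagents that add atoms: dimethyl sulfate, COS(=O)(=O)OC
Why: Reductive methylation (quinone reduction by Na2S2O4, then phase-transfer Williamson methylation of both phenoxides) gives a fully substituted arene that cannot be iodinated later.

Step 13
Reactants: 17 11,12,14-trimethoxyabieta-8,11,13-triene-19-nitrile
Product: 18 11,12,14-trimethoxy-7-oxoabieta-8,11,13-triene-19-nitrile
Conditions: CrO3, AcOH–H2O, rt
Reagents that add atoms: chromium trioxide, O=[Cr](=O)=O
Why: Benzylic oxidation by CrO3 takes the C7 methylene, the only unhindered benzylic CH2, since the isopropyl methine lies between two methoxy groups.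

Step 14
Reactants: 18 11,12,14-trimethoxy-7-oxoabieta-8,11,13-triene-19-nitrile
Product: 20 11,12,14-trimethoxyabieta-6,8,11,13-tetraene-19-nitrile, via 7-alcohol 19 (not isolated)
Conditions: NaBH4, MeOH–THF, 0 °C; then TsOH·H2O (cat.), toluene, 80 °C
Reagents that add atoms: none
Why: Hydride reduction of the aryl ketone and acid-catalysed E1 dehydration through the methoxy-stabilised C7 cation give the conjugated Δ6-alkene, so the C7 configuration of 19 does not matter.

Step 15
Reactants: 20 11,12,14-trimethoxyabieta-6,8,11,13-tetraene-19-nitrile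
Product: 22 11,12,14-trimethoxy-6-oxoabieta-8,11,13-triene-19-nitrile, via 6α,7α-epoxide 21 (not isolated)
Conditions: dimethyldioxirane, acetone, −20 °C; evaporate; ZnI2 (cat.), CH2Cl2, 0 °C
Reagents that add atoms: dimethyldioxirane, CC1(C)OO1
Why: Neutral epoxidation from the α face (the β face is covered by C20) and Meinwald rearrangement (ZnI2 opens the epoxide at benzylic C7, a 1,2-hydride shift from C6 follows) give the 6-ketone as in the 1,2-dihydronaphthalene oxide to 2-tetralone conversion, and the base-free medium leaves C5 unchanged.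

Step 16
Reactants: 22 11,12,14-trimethoxy-6-oxoabieta-8,11,13-triene-19-nitrile
Product: 23 6β-hydroxy-11,12,14-trimethoxyabieta-8,11,13-triene-19-nitrile
Conditions: NaBH4, EtOH, −20 °C; aq. NH4Cl work-up
Reagents that add atoms: none
Why: Hydride reduction of the ketone occurs from the α face because the β face is screened by the syn-axial C20 methyl and C19 nitrile, which sets the axial 6β-hydroxyl; the cold, near-neutral work-up keeps the alkoxide from adding to C19.

Step 17
Reactants: 23 6β-hydroxy-11,12,14-trimethoxyabieta-8,11,13-triene-19-nitrile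
Product: 26 6β,20-epoxy-11,12,14-trimethoxyabieta-8,11,13-triene-19-nitrile, via hypoiodite 24 (not isolated), via 20-iodo alcohol 25 (not isolated)
Conditions: PhI(OAc)2, I2, cyclohexane–CH2Cl2, hν (tungsten lamp), 20 °C
Reagents that add atoms: none
Why: Acetyl hypoiodite made from PhI(OAc)2 and I2 converts the 6β-hydroxyl into hypoiodite 24, light cleaves its O–I bond, the 6β-alkoxy radical abstracts a C20 hydrogen through a six-membered transition state (1,5-hydrogen transfer), iodine caps the C20 radical to give 25, and the 6β-oxygen displaces the iodide. The closest known reaction is the hypoiodite reaction of 6β-hydroxy steroids, which gives 6β,19-ethers from the syn-axial angular methyl. The one new ring, the tetrahydrofuran O–C6–C5–C10–C20, closes by 5-exo-tet substitution at C20. No stereocentre is created, since the C6–O bond is never broken and C5 and C10 are untouched. The step needs site selectivity for C20–H and a preference for hydrogen transfer over β-scission of C6–C7 to a benzylic radical. The trans-fused skeleton holds the axial 6β-oxygen close to C20 only (C19 has no hydrogen, the equatorial C18 methyl points away, the arene has no free position), and photolysis at or below room temperature should favour the lower-barrier hydrogen transfer.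

Step 18
Reactants: 26 6β,20-epoxy-11,12,14-trimethoxyabieta-8,11,13-triene-19-nitrile
Product: 27 6β,20-epoxy-11,12,14-trimethoxy-7-oxoabieta-8,11,13-triene-19-nitrile
Conditions: CrO3, AcOH, rt
Reagents that add atoms: chromium trioxide, O=[Cr](=O)=O
Why: Benzylic oxidation by CrO3 at C7, as in step 13, places the ketone next to the C6–O bond, while the ether C–H bonds are less reactive than the benzylic ones.

Step 19
Reactants: 27 6β,20-epoxy-11,12,14-trimethoxy-7-oxoabieta-8,11,13-triene-19-nitrile
Product: 28 20-hydroxy-11,12,14-trimethoxy-7-oxoabieta-8,11,13-triene-19-nitrile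
Conditions: SmI2, THF–MeOH, −78 °C
Reagents that add atoms: none
Why: Reductive cleavage of an α-alkoxy ketone by SmI2: the ketyl expels the pseudo-axial C6–O bond, which is aligned with the carbonyl π system, and methanol protonates the samarium enolate at C6, so the oxygen ends on C20 and C5 is not touched.

Step 20
Reactants: 28 20-hydroxy-11,12,14-trimethoxy-7-oxoabieta-8,11,13-triene-19-nitrile
Product: 30 11,12,14-trimethoxy-7-oxoabieta-8,11,13-trien-19,20-olide, via iminolactone 29 (not isolated)
Conditions: 3 M HCl, dioxane, 60 °C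
Reagents that add atoms: water, O
Why: Intramolecular Pinner reaction: the C20 hydroxyl, syn-axial to the protonated nitrile, adds to C19 to form the six-membered iminolactone, which water hydrolyses to the δ-lactone, and any cyclic imidate or 7,20-hemiketal already present converges on the same product.

Step 21
Reactants: 30 11,12,14-trimethoxy-7-oxoabieta-8,11,13-trien-19,20-olide
Product: 31 12-methoxy-7,11,14-trioxoabieta-8,12-dien-19,20-olide
Conditions: AgO, 6 M HNO3, dioxane, rt
Reagents that add atoms: water, O
Why: Oxidative demethylation of the para-dimethoxy pair at C11 and C14 (arene radical cation, water addition at both carbons, loss of methanol) gives the para-quinone with the 12-methoxy group kept, and AgO is strong enough for an arene that carries an acyl group.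

Step 22
Reactants: 31 12-methoxy-7,11,14-trioxoabieta-8,12-dien-19,20-olide
Product: 32 11,14-dihydroxy-12-methoxy-7-oxoabieta-8,11,13-trien-19,20-olide (target)
Conditions: Na2S2O4, H2O–EtOAc, rt, argon
Reagents that add atoms: none
Why: Reduction of the quinone by Na2S2O4 gives the hydroquinone, whose 14-hydroxyl is hydrogen-bonded to the C7 ketone; the ketone and the lactone are not reduced.

**Compound list**

1 | (+)-podocarpic acid (12-hydroxypodocarpa-8,11,13-trien-19-oic acid) | Oc1cc2c(cc1)CC[C@@H]1[C@]2(C)CCC[C@]1(C)C(=O)O | starting material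
2 | methyl 12-methoxypodocarpa-8,11,13-trien-19-oate | COc1cc2c(cc1)CC[C@@H]1[C@]2(C)CCC[C@]1(C)C(=O)OC | intermediate
3 | acetyl chloride | CC(=O)Cl | starting material
4 | methyl 13-acetyl-12-methoxypodocarpa-8,11,13-trien-19-oate | COc1cc2c(cc1C(C)=O)CC[C@@H]1[C@]2(C)CCC[C@]1(C)C(=O)OC | intermediate
5 | methyl 13-(2-hydroxypropan-2-yl)-12-methoxypodocarpa-8,11,13-trien-19-oate | COc1cc2c(cc1C(C)(C)O)CC[C@@H]1[C@]2(C)CCC[C@]1(C)C(=O)OC | intermediate
6 | methyl 12-methoxyabieta-8,11,13-trien-19-oate | COc1cc2c(cc1C(C)C)CC[C@@H]1[C@]2(C)CCC[C@]1(C)C(=O)OC | intermediate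
7 | 12-methoxyabieta-8,11,13-trien-19-oic acid | COc1cc2c(cc1C(C)C)CC[C@@H]1[C@]2(C)CCC[C@]1(C)C(=O)O | intermediate
8 | 12-methoxyabieta-8,11,13-trien-19-oyl chloride (not isolated) | COc1cc2c(cc1C(C)C)CC[C@@H]1[C@]2(C)CCC[C@]1(C)C(=O)Cl | intermediate
9 | 12-methoxyabieta-8,11,13-trien-19-amide | COc1cc2c(cc1C(C)C)CC[C@@H]1[C@]2(C)CCC[C@]1(C)C(N)=O | intermediate
10 | 12-methoxyabieta-8,11,13-triene-19-nitrile | COc1cc2c(cc1C(C)C)CC[C@@H]1[C@]2(C)CCC[C@]1(C)C#N | intermediate
11 | 12-hydroxyabieta-8,11,13-triene-19-nitrile | Oc1cc2c(cc1C(C)C)CC[C@@H]1[C@]2(C)CCC[C@]1(C)C#N | intermediate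
12 | 11,12-dioxoabieta-8,13-diene-19-nitrile (ortho-quinone, not isolated) | O=C1C(=O)C2=C(C=C1C(C)C)CC[C@@H]1[C@]2(C)CCC[C@]1(C)C#N | intermediate
13 | 11,12-dihydroxyabieta-8,11,13-triene-19-nitrile | Oc1c(O)c2c(cc1C(C)C)CC[C@@H]1[C@]2(C)CCC[C@]1(C)C#N | intermediate
14 | 11-hydroxy-12-methoxyabieta-8,11,13-triene-19-nitrile | COc1c(O)c2c(cc1C(C)C)CC[C@@H]1[C@]2(C)CCC[C@]1(C)C#N | intermediate
15 | 12-methoxy-11,14-dioxoabieta-8,12-diene-19-nitrile | COC=1C(=O)C2=C(C(=O)C=1C(C)C)CC[C@@H]1[C@]2(C)CCC[C@]1(C)C#N | intermediate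
16 | 11,14-dihydroxy-12-methoxyabieta-8,11,13-triene-19-nitrile (hydroquinone, not isolated) | COc1c(O)c2c(c(O)c1C(C)C)CC[C@@H]1[C@]2(C)CCC[C@]1(C)C#N | intermediate
17 | 11,12,14-trimethoxyabieta-8,11,13-triene-19-nitrile | COc1c(OC)c2c(c(OC)c1C(C)C)CC[C@@H]1[C@]2(C)CCC[C@]1(C)C#N | intermediate
18 | 11,12,14-trimethoxy-7-oxoabieta-8,11,13-triene-19-nitrile | COc1c(OC)c2c(c(OC)c1C(C)C)C(=O)C[C@@H]1[C@]2(C)CCC[C@]1(C)C#N | intermediate
19 | 7-hydroxy-11,12,14-trimethoxyabieta-8,11,13-triene-19-nitrile (C7 epimers, centre lost in the same flask, not isolated) | COc1c(OC)c2c(c(OC)c1C(C)C)C(O)C[C@@H]1[C@]2(C)CCC[C@]1(C)C#N | intermediate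
20 | 11,12,14-trimethoxyabieta-6,8,11,13-tetraene-19-nitrile | COc1c(OC)c2c(c(OC)c1C(C)C)C=C[C@@H]1[C@]2(C)CCC[C@]1(C)C#N | intermediate
21 | 6α,7α-epoxy-11,12,14-trimethoxyabieta-8,11,13-triene-19-nitrile (not isolated) | COc1c(OC)c2c(c(OC)c1C(C)C)[C@@H]3O[C@@H]3[C@@H]1[C@]2(C)CCC[C@]1(C)C#N | intermediate
22 | 11,12,14-trimethoxy-6-oxoabieta-8,11,13-triene-19-nitrile | COc1c(OC)c2c(c(OC)c1C(C)C)CC(=O)[C@@H]1[C@]2(C)CCC[C@]1(C)C#N | intermediate
23 | 6β-hydroxy-11,12,14-trimethoxyabieta-8,11,13-triene-19-nitrile (key-step precursor) | COc1c(OC)c2c(c(OC)c1C(C)C)C[C@@H](O)[C@@H]1[C@]2(C)CCC[C@]1(C)C#N | intermediate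
24 | 6β-iodooxy-11,12,14-trimethoxyabieta-8,11,13-triene-19-nitrile (hypoiodite, not isolated) | COc1c(OC)c2c(c(OC)c1C(C)C)C[C@@H](OI)[C@@H]1[C@]2(C)CCC[C@]1(C)C#N | intermediate
25 | 6β-hydroxy-20-iodo-11,12,14-trimethoxyabieta-8,11,13-triene-19-nitrile (not isolated) | COc1c(OC)c2c(c(OC)c1C(C)C)C[C@@H](O)[C@@H]1[C@]2(CI)CCC[C@]1(C)C#N | intermediate
26 | 6β,20-epoxy-11,12,14-trimethoxyabieta-8,11,13-triene-19-nitrile (key-step product) | COc1c(OC)c2c(c(OC)c1C(C)C)C[C@@H]3[C@@H]1[C@]2(CO3)CCC[C@]1(C)C#N | intermediate
27 | 6β,20-epoxy-11,12,14-trimethoxy-7-oxoabieta-8,11,13-triene-19-nitrile | COc1c(OC)c2c(c(OC)c1C(C)C)C(=O)[C@@H]3[C@@H]1[C@]2(CO3)CCC[C@]1(C)C#N | intermediate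
28 | 20-hydroxy-11,12,14-trimethoxy-7-oxoabieta-8,11,13-triene-19-nitrile | COc1c(OC)c2c(c(OC)c1C(C)C)C(=O)C[C@@H]1[C@]2(CO)CCC[C@]1(C)C#N | intermediate
29 | 19-imino-11,12,14-trimethoxy-19,20-epoxyabieta-8,11,13-trien-7-one (iminolactone, not isolated) | COc1c(OC)c2c(c(OC)c1C(C)C)C(=O)C[C@@H]1[C@]23CCC[C@]1(C)C(=N)OC3 | intermediate
30 | 11,12,14-trimethoxy-7-oxoabieta-8,11,13-trien-19,20-olide | COc1c(OC)c2c(c(OC)c1C(C)C)C(=O)C[C@@H]1[C@]23CCC[C@]1(C)C(=O)OC3 | intermediate
31 | 12-methoxy-7,11,14-trioxoabieta-8,12-dien-19,20-olide | COC=1C(=O)C2=C(C(=O)C=1C(C)C)C(=O)C[C@@H]1[C@]23CCC[C@]1(C)C(=O)OC3 | intermediate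
32 | 11,14-dihydroxy-12-methoxy-7-oxoabieta-8,11,13-trien-19,20-olide | COc1c(O)c2c(c(O)c1C(C)C)C(=O)C[C@@H]1[C@]23CCC[C@]1(C)C(=O)OC3 | target

**Count and risks**

Total steps: 22. Longest linear sequence: 22 steps (fully linear from 1).

Step 17. The alkoxy radical may cleave the C6–C7 bond to a benzylic radical faster than it abstracts hydrogen from C20, and the oxidising iodine medium may attack the new ether again at C20. The fallback sets out from 23 and comes back at 26 by nitrite photolysis (Barton reaction), run cold and without iodine or oxidant. NOCl in pyridine at −20 °C should give the 6β-nitrite F1. Irradiation (Hg lamp, Pyrex, toluene, 0 °C) moves NO to C20, and warming in i-PrOH isomerises the nitroso compound to 6β-hydroxy-20-(hydroxyimino)-11,12,14-trimethoxyabieta-8,11,13-triene-19-nitrile F2. Deoximation with aqueous NaHSO3 and dilute acid frees the C20 aldehyde, which closes onto the 6β-hydroxyl as the 6β,20-epoxy-20-hydroxy lactol F3. Et3SiH and BF3·OEt2 in CH2Cl2 at −40 °C reduce the lactol through its oxocarbenium ion to ether 26.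

Step 18. The C7 methylene is deactivated by the neighbouring C6–O bond, so CrO3 may instead oxidise the ether C–H bonds or demethylate the electron-rich ring. The fallback sets out from 26 and comes back at 27 by halogenation, solvolysis and alcohol oxidation. Radical bromination with NBS (hν, PhCF3, 60 °C) should give the 7-bromo-6β,20-epoxy nitrile F4; the arene has no free position for ring bromination. AgNO3 in aqueous acetone hydrolyses the benzylic bromide to the 7-hydroxy-6β,20-epoxy nitrile F5. Dess–Martin periodinane in CH2Cl2 oxidises F5 to ketone 27.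

Step 10. Methylation may not discriminate well between O11 and O12, may run on to the dimethyl ether, and the catechol may be lost to air oxidation. The fallback sets out from 11 and comes back at 14, bypassing steps 9 and 10, and fixes the position of each oxygen by the order of events. NBS in MeCN at 0 °C brominates the only free ortho position of the phenol to give 11-bromo-12-hydroxyabieta-8,11,13-triene-19-nitrile F6. MeI and K2CO3 in acetone give 11-bromo-12-methoxyabieta-8,11,13-triene-19-nitrile F7. Palladium-catalysed hydroxylation of the aryl bromide (Pd2(dba)3, tBuXPhos, KOH, dioxane–H2O, 100 °C) then gives 14.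

Further compounds
F1 | step 17 | 6β-nitrosooxy-11,12,14-trimethoxyabieta-8,11,13-triene-19-nitrile (6β-nitrite) | COc1c(OC)c2c(c(OC)c1C(C)C)C[C@@H](ON=O)[C@@H]1[C@]2(C)CCC[C@]1(C)C#N
F2 | step 17 | 6β-hydroxy-20-(hydroxyimino)-11,12,14-trimethoxyabieta-8,11,13-triene-19-nitrile (E-oxime) | COc1c(OC)c2c(c(OC)c1C(C)C)C[C@@H](O)[C@@H]1[C@]2(/C=N/O)CCC[C@]1(C)C#N
F3 | step 17 | 6β,20-epoxy-20-hydroxy-11,12,14-trimethoxyabieta-8,11,13-triene-19-nitrile (lactol, both anomers) | COc1c(OC)c2c(c(OC)c1C(C)C)C[C@@H]3[C@@H]1[C@]2(C(O)O3)CCC[C@]1(C)C#N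
F4 | step 18 | 7-bromo-6β,20-epoxy-11,12,14-trimethoxyabieta-8,11,13-triene-19-nitrile (C7 epimers) | COc1c(OC)c2c(c(OC)c1C(C)C)C(Br)[C@@H]3[C@@H]1[C@]2(CO3)CCC[C@]1(C)C#N
F5 | step 18 | 6β,20-epoxy-7-hydroxy-11,12,14-trimethoxyabieta-8,11,13-triene-19-nitrile (C7 epimers) | COc1c(OC)c2c(c(OC)c1C(C)C)C(O)[C@@H]3[C@@H]1[C@]2(CO3)CCC[C@]1(C)C#N
F6 | step 10 | 11-bromo-12-hydroxyabieta-8,11,13-triene-19-nitrile | Oc1c(Br)c2c(cc1C(C)C)CC[C@@H]1[C@]2(C)CCC[C@]1(C)C#N
F7 | step 10 | 11-bromo-12-methoxyabieta-8,11,13-triene-19-nitrile | COc1c(Br)c2c(cc1C(C)C)CC[C@@H]1[C@]2(C)CCC[C@]1(C)C#N
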